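**Retrosynthetic overview**

- The target is opened to its benzyl ester/benzyl ether; the ketone comes from a Weinreb amide and undecylmagnesium bromide, and the amide from a homophthalate-type dibenzyl diester by hydrolysis of its unhindered arylacetic ester.
- Key disconnection: the ring bonds C1–CO2Bn and C6–CH2 of that diester are cut together, back to 3-(benzyloxy)-5-methoxybenzyne and dibenzyl malonate, whose C–C bond the aryne enters.
- Feature used: on the benzene ring the carboxyl carbon C1 and the acylmethyl-bearing carbon C6 are neighbours, and the oxygen-bearing C2 sits beside C1. This is the ortho acyl/acylmethyl pattern, with an alkoxy group next to the acyl carbon, that a 3-alkoxyaryne delivers.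
- The aryne precursor comes from 3-(benzyloxy)-2-bromo-5-methoxyphenol by O-silylation, Br/Li exchange, retro-Brook shift and triflation. The bromine is placed on the symmetric bis-MOM ether of 5-methoxyresorcinol, where the carbon between the two acetal oxygens is unique. The benzyl group is added only afterwards, so no choice between an OBn-flanked and an OMe-flanked site arises and no benzyl ether is exposed to a prolonged lithiation.
- Rings: the benzene ring comes from 5-methoxyresorcinol and no ring is built. The only closure is a transient four-membered ring inside the key step, which opens again.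

Key step: step 6

Remark: the target is drawn as the open keto acid. It can equilibrate with a cyclic lactol and lose water to an isocoumarin under acid or heat, so the last step and the isolation are kept neutral and cold.

**Route**

Step 1
Reactants: 1 5-methoxyresorcinol
Product: 2 1-methoxy-3,5-bis(methoxymethoxy)benzene
Conditions: NaH (2.4 equiv), MOMCl (2.4 equiv), THF–DMF, 0 °C to rt
Reagents that add atoms: chloromethyl methyl ether, COCCl
Why: Williamson-type O-alkylation of both phenoxides by the hard electrophile MOMCl should give the bis-acetal, whose two chelating OCH2OMe groups flank only C2.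

Step 2
Reactants: 2 1-methoxy-3,5-bis(methoxymethoxy)benzene
Product: 4 2-bromo-5-methoxy-1,3-bis(methoxymethoxy)benzene, via aryllithium 3 (not isolated)
Conditions: n-BuLi (1.1 equiv), THF, 0 °C to rt; then BrCl2C–CCl2Br (1.2 equiv), −78 °C to rt
Reagents that add atoms: 1,2-dibromo-1,1,2,2-tetrachloroethane, BrC(Cl)(Cl)C(Cl)(Cl)Br
Why: Directed ortho-metalation should take place at C2, the only proton held between two chelating OMOM groups (C4 and C6 have one OMOM and a weaker OMe director), and bromine transfer from the polyhaloethane to the aryllithium then gives the bromide.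

Step 3
Reactants: 4 2-bromo-5-methoxy-1,3-bis(methoxymethoxy)benzene
Product: 5 2-bromo-5-methoxybenzene-1,3-diol
Conditions: 3 M HCl (aq), MeOH, 40 °C
Reagents that add atoms: none
Why: Acid-catalysed acetal exchange with methanol should remove both MOM groups as dimethoxymethane, while the aryl bromide is inert to dilute acid at this temperature.

Step 4
Reactants: 5 2-bromo-5-methoxybenzene-1,3-diol
Product: 6 3-(benzyloxy)-2-bromo-5-methoxyphenol
Conditions: BnBr (1.0 equiv), K2CO3 (1.1 equiv), acetone, 50 °C; chromatography, recovered 5 recycled
Reagents that add atoms: benzyl bromide, BrCc1ccccc1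
Why: Williamson etherification of a symmetric diol with one equivalent of benzyl bromide can give only one mono-ether, which should be separable from unreacted diol and from the bis-ether.

Step 5
Reactants: 6 3-(benzyloxy)-2-bromo-5-methoxyphenol
Product: 9 3-(benzyloxy)-5-methoxy-2-(trimethylsilyl)phenyl trifluoromethanesulfonate, via aryl trimethylsilyl ether 7 (not isolated), via lithium phenolate 8 (not isolated)
Conditions: HMDS (1.0 equiv), THF, 65 °C, then evaporation; n-BuLi (1.1 equiv), THF, −100 to −78 °C; Tf2O (1.2 equiv), −100 to −78 °C; NaHCO3 (aq)
Reagents that add atoms: hexamethyldisilazane, C[Si](C)(C)N[Si](C)(C)C; trifluoromethanesulfonic anhydride, O=S(=O)(OS(=O)(=O)C(F)(F)F)C(F)(F)F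
Why: O-silylation, bromine–lithium exchange (much faster at −100 °C than benzylic deprotonation of the benzyl ether) and 1,3-O-to-C silyl migration (retro-Brook rearrangement) should put silicon on the former C–Br carbon, and the lithium phenolate is triflated in the same flask, so the acid-labile electron-rich C–Si bond appears only together with the deactivating triflate.

Step 6
Reactants: 9 3-(benzyloxy)-5-methoxy-2-(trimethylsilyl)phenyl trifluoromethanesulfonate; 10 dibenzyl malonate
Product: 12 benzyl 2-(benzyloxy)-6-[2-(benzyloxy)-2-oxoethyl]-4-methoxybenzoate, via 3-(benzyloxy)-5-methoxybenzyne 11 (not isolated)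
Conditions: 10 (1.2 equiv), CsF (2.5 equiv), MeCN (0.05 M), 60–80 °C
Reagents that add atoms: none
Why: Fluoride attacks silicon of 9 and triflate leaves to give aryne 11; the cesium enolate of 10 adds through carbon to the aryne carbon remote from the benzyloxy group, the aryl anion so formed (ortho to OBn) closes onto one ester carbonyl in a 4-exo-trig addition to a benzocyclobutene alkoxide, and this four-membered ring opens by retro-aldol-type C–C cleavage to the aryl benzyl ester and an ester-stabilised benzylic anion that is protonated by further malonate. The closest known reaction type is the insertion of arynes from 2-silylaryl triflates into the C–C sigma bond of malonates and beta-ketoesters (aryne acyl-alkylation), applied here to a new aryne. No ring remains and no stereocentre is formed; the transient cyclobutene only relays the benzyloxycarbonyl group from the malonate carbon to the ring. The step needs regioselective addition to an unsymmetrical aryne, which the inductively withdrawing OBn group beside the triple bond should secure by making the distal aryne carbon the electrophilic one and stabilising charge at the proximal carbon, so that CH2CO2Bn lands on the future C6 and CO2Bn on the future C1 next to the oxygen; the more remote OMe should have only a minor influence. It also needs closure of the aryl anion onto the ester to outrun its protonation, which dilute aprotic conditions and the adjacent ester carbonyl should favour.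

Step 7
Reactants: 12 benzyl 2-(benzyloxy)-6-[2-(benzyloxy)-2-oxoethyl]-4-methoxybenzoate
Product: 13 2-{3-(benzyloxy)-2-[(benzyloxy)carbonyl]-5-methoxyphenyl}acetic acid
Conditions: LiOH·H2O (1.1 equiv), THF–H2O (3:1), 0 °C to rt; then 1 M HCl to pH 3
Reagents that add atoms: lithium hydroxide, [Li+].[OH-]
Why: Saponification should touch only the unhindered arylacetic ester, because the benzoate lies between two ortho substituents and is shielded from hydroxide.

Step 8
Reactants: 13 2-{3-(benzyloxy)-2-[(benzyloxy)carbonyl]-5-methoxyphenyl}acetic acid
Product: 15 benzyl 2-(benzyloxy)-4-methoxy-6-{2-[methoxy(methyl)amino]-2-oxoethyl}benzoate, via acyl imidazole 14 (not isolated)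
Conditions: CDI (1.2 equiv), CH2Cl2, rt; then MeNHOMe·HCl (1.5 equiv), rt
Reagents that add atoms: N,O-dimethylhydroxylamine hydrochloride, CNOC.Cl
Why: Activation of the acid as its acyl imidazole and aminolysis by N,O-dimethylhydroxylamine (Weinreb amide formation) should proceed at room temperature without touching the hindered aryl ester.

Step 9
Reactants: 15 benzyl 2-(benzyloxy)-4-methoxy-6-{2-[methoxy(methyl)amino]-2-oxoethyl}benzoate; 16 1-bromoundecane
Product: 18 benzyl 2-(benzyloxy)-4-methoxy-6-(2-oxotridecyl)benzoate, via undecylmagnesium bromide 17 (not isolated)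
Conditions: 16, Mg turnings, cat. I2, THF, 40 °C; this solution (1.5 equiv) added to 15, THF, −20 to 0 °C; sat. NH4Cl (aq)
Reagents that add atoms: none
Why: In the Weinreb ketone synthesis the Grignard reagent adds once to the N-methoxy-N-methylamide to give a magnesium chelate that releases the ketone only on quench, while the di-ortho-substituted benzoate is too hindered to compete at this temperature.

Step 10
Reactants: 18 benzyl 2-(benzyloxy)-4-methoxy-6-(2-oxotridecyl)benzoate
Product: 19 2-hydroxy-4-methoxy-6-(2-oxotridecyl)benzoic acid
Conditions: H2 (1 atm), 10% Pd/C, EtOAc, rt; filtration, evaporation below 30 °C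
Reagents that add atoms: none
Why: Catalytic hydrogenolysis should cleave the benzyl ester and the benzyl aryl ether as toluene under neutral conditions that leave the aliphatic ketone and the methyl ether untouched.

**Compound list**

1 | 5-methoxyresorcinol | COc1cc(O)cc(O)c1 | starting material
2 | 1-methoxy-3,5-bis(methoxymethoxy)benzene | COCOc1cc(OC)cc(OCOC)c1 | intermediate
3 | [4-methoxy-2,6-bis(methoxymethoxy)phenyl]lithium | COCOc1cc(OC)cc(OCOC)c1[Li] | intermediate
4 | 2-bromo-5-methoxy-1,3-bis(methoxymethoxy)benzene | COCOc1cc(OC)cc(OCOC)c1Br | intermediate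
5 | 2-bromo-5-methoxybenzene-1,3-diol | COc1cc(O)c(Br)c(O)c1 | intermediate
6 | 3-(benzyloxy)-2-bromo-5-methoxyphenol | COc1cc(O)c(Br)c(OCc2ccccc2)c1 | intermediate
7 | [3-(benzyloxy)-2-bromo-5-methoxyphenoxy]trimethylsilane | COc1cc(O[Si](C)(C)C)c(Br)c(OCc2ccccc2)c1 | intermediate
8 | lithium 3-(benzyloxy)-5-methoxy-2-(trimethylsilyl)phenolate | [Li+].COc1cc([O-])c([Si](C)(C)C)c(OCc2ccccc2)c1 | intermediate
9 | 3-(benzyloxy)-5-methoxy-2-(trimethylsilyl)phenyl trifluoromethanesulfonate | COc1cc(OCc2ccccc2)c([Si](C)(C)C)c(OS(=O)(=O)C(F)(F)F)c1 | intermediate
10 | dibenzyl malonate | O=C(CC(=O)OCc1ccccc1)OCc1ccccc1 | starting material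
11 | 3-(benzyloxy)-5-methoxybenzyne (triple bond between the former C–OTf and C–Si carbons) | COC1=CC#CC(OCc2ccccc2)=C1 | intermediate
12 | benzyl 2-(benzyloxy)-6-[2-(benzyloxy)-2-oxoethyl]-4-methoxybenzoate | COc1cc(CC(=O)OCc2ccccc2)c(C(=O)OCc2ccccc2)c(OCc2ccccc2)c1 | intermediate
13 | 2-{3-(benzyloxy)-2-[(benzyloxy)carbonyl]-5-methoxyphenyl}acetic acid | COc1cc(CC(=O)O)c(C(=O)OCc2ccccc2)c(OCc2ccccc2)c1 | intermediate
14 | benzyl 2-(benzyloxy)-6-[2-(1H-imidazol-1-yl)-2-oxoethyl]-4-methoxybenzoate | COc1cc(CC(=O)n2ccnc2)c(C(=O)OCc2ccccc2)c(OCc2ccccc2)c1 | intermediate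
15 | benzyl 2-(benzyloxy)-4-methoxy-6-{2-[methoxy(methyl)amino]-2-oxoethyl}benzoate | COc1cc(CC(=O)N(C)OC)c(C(=O)OCc2ccccc2)c(OCc2ccccc2)c1 | intermediate
16 | 1-bromoundecane | CCCCCCCCCCCBr | starting material
17 | undecylmagnesium bromide | CCCCCCCCCCC[Mg]Br | intermediate
18 | benzyl 2-(benzyloxy)-4-methoxy-6-(2-oxotridecyl)benzoate | CCCCCCCCCCCC(=O)Cc1cc(OC)cc(OCc2ccccc2)c1C(=O)OCc1ccccc1 | intermediate
19 | 2-hydroxy-4-methoxy-6-(2-oxotridecyl)benzoic acid | CCCCCCCCCCCC(=O)Cc1cc(OC)cc(O)c1C(=O)O | target

**Step count**

Total steps: 10. Longest linear sequence: 10 steps (1 to 19); compounds 10 and 16 enter as purchased materials.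

**Steps most likely to fail, with fallbacks**

Step 6. The aryl anion may be protonated by malonate before it closes onto the ester, which gives simple alpha-arylation. The product enolate may also add to a second aryne, or the regioselectivity of addition may erode. The fallback leaves the aryne and builds the two carbon substituents one after the other, setting out from 9 and returning at 13. Negishi coupling of the triflate of 9 with MeZnCl and PdCl2(dppf) in THF should give 1-(benzyloxy)-5-methoxy-3-methyl-2-(trimethylsilyl)benzene F1. Ipso-iododesilylation with ICl in CH2Cl2 at low temperature should give 1-(benzyloxy)-2-iodo-5-methoxy-3-methylbenzene F2. Palladium-catalysed benzyloxycarbonylation (CO at 1 atm, benzyl alcohol, Pd(OAc)2, Xantphos, K2CO3, toluene, 90 °C) should give benzyl 2-(benzyloxy)-4-methoxy-6-methylbenzoate F3. Lateral lithiation of the ortho-methyl group with LiN(i-Pr)2 in THF at −78 °C should give the benzylic lithium species of the toluate F4, which is carboxylated with CO2 and acidified to 13. Step 7 is then not needed.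

Step 9. The basic Grignard reagent may deprotonate the acidic aryl-CH2 group of the amide, which returns the amide on quench, or it may begin to attack the aryl ester. The fallback uses a non-basic organozinc reagent in a Fukuyama ketone synthesis, setting out from 13 and returning at 18. Thioesterification of 13 with ethanethiol (EDC·HCl, cat. DMAP, CH2Cl2) should give benzyl 2-(benzyloxy)-6-[2-(ethylsulfanyl)-2-oxoethyl]-4-methoxybenzoate F5. Zinc insertion into 16 (Zn dust, LiCl, THF, 50 °C) should give undecylzinc bromide F6, and coupling of F5 with F6 under PdCl2(PPh3)2 catalysis in THF–toluene at rt should give 18. Step 8 is then not needed.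

Step 2. Lithiation may take place partly at C4/C6, between an OMOM and the OMe group, which would carry a regioisomeric bromide forward. The fallback fixes the bromine position by electrophilic bromination and selective reduction, setting out from 1 and returning at 5. Exhaustive bromination of 1 (Br2, 3 equiv, CHCl3, 0 °C) should give 2,4,6-tribromo-5-methoxybenzene-1,3-diol F7. Reduction with Na2SO3 and NaOH in aqueous methanol should remove the two bromines para to a hydroxyl group through their dienone tautomers and leave the bromine between the two hydroxyls, giving 5. Steps 1 and 3 are then not needed.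

**Further compounds**

F1 | step 6 | 1-(benzyloxy)-5-methoxy-3-methyl-2-(trimethylsilyl)benzene | COc1cc(C)c([Si](C)(C)C)c(OCc2ccccc2)c1
F2 | step 6 | 1-(benzyloxy)-2-iodo-5-methoxy-3-methylbenzene | COc1cc(C)c(I)c(OCc2ccccc2)c1
F3 | step 6 | benzyl 2-(benzyloxy)-4-methoxy-6-methylbenzoate | COc1cc(C)c(C(=O)OCc2ccccc2)c(OCc2ccccc2)c1
F4 | step 6 | ({3-(benzyloxy)-2-[(benzyloxy)carbonyl]-5-methoxyphenyl}methyl)lithium | [Li]Cc1cc(OC)cc(OCc2ccccc2)c1C(=O)OCc1ccccc1
F5 | step 9 | benzyl 2-(benzyloxy)-6-[2-(ethylsulfanyl)-2-oxoethyl]-4-methoxybenzoate | CCSC(=O)Cc1cc(OC)cc(OCc2ccccc2)c1C(=O)OCc1ccccc1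
F6 | step 9 | undecylzinc bromide | CCCCCCCCCCC[Zn]Br
F7 | step 2 | 2,4,6-tribromo-5-methoxybenzene-1,3-diol | COc1c(Br)c(O)c(Br)c(O)c1Br
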